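Write the reagent balance first: on the way to tris adduct the limiting reagent in Saturday's flask is substrate, at 20 mM, since the 120 mM of reagent is more than 3 times that, while in Tuesday's flask it is the reagent, at 40.0 mM, which is less than 3 times that.

| setting | south-east | south-west | Tuesday's | Saturday's |
|---|---|---|---|---|
| substrate | 13 mM | 10 mM | 20 mM | 20 mM |
| reagent | 40 mM | 40 mM | 40.0 mM | 120 mM |
| remark | run made earlier | run made earlier |  |  |
| time |  |  | 40 h | 40 h |

| run | time / h | mono adduct / % |
|---|---|---|
| south-east | 5.00 | 34 |
| south-east | 10.0 | 46 |
| south-east | 15.0 | 57 |
| south-east | 20.0 | 58 |
| south-east | 25.0 | 59 |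
| south-west | 2.00 | 15 |
| south-west | 4.00 | 28 |
| south-west | 6.00 | 30 |
| south-west | 12.0 | 46 |
| south-west | 25.0 | 50 |

(readings scatter by 2 percentage points)

- which of the two there is more of at the end, Tuesday's (tris adduct / mono adduct)
- which of the two there is more of at the end, Saturday's (tris adduct / mono adduct)
- final mono adduct, as a percentage of the substrate charged, in Tuesday's
- final mono adduct, as a percentage of the substrate charged, in Saturday's

- for mono adduct the crystals are counted in
- as a solid, counted per litre of solution: crystals
- the earlier runs were read with a standard deviation of 2 percentage points
- reactions considered so far: substrate + reagent -> mono adduct; reagent + mono adduct -> bis adduct; reagent + bis adduct -> tris adduct; mono adduct <-> isomer of the product; crystals <-> mono adduct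

One reagent turns a substrate into mono adduct and two more turn that into tris adduct, so the whole charge as tris adduct needs 60.0 mM of reagent, the tris demand. Once substrate is consumed and bis adduct is small, the tris adduct share is the reagent used minus the substrate charged, over the tris demand minus the substrate charged.

Tuesday's c(reagent) falls short of the demand, which leaves room for 50.0 % tris adduct once every substrate has reacted. Saturday's charge is twice the demand. The first chemist treats mono adduct as a dissolved intermediate. Saturday's flask gets 4.80 times the charged reagent multiplied by hours of the south-east run's last reading, so she expects Saturday's flask to end near the demand, with 50.0 % of its reagent left.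

The second chemist reads the last readings of the runs: 59 % mono adduct in the south-east run and 50 % in the south-west run, each within 2 percentage points. What is not mono adduct comes to 5.33 mM and 5.00 mM, nearly equal amounts at different loadings, and he reads that as a fixed amount lost from solution, with the remaining mono adduct kept as crystals. Subtracting the south-east amount from Tuesday's charge gives him 73.4 % mono adduct, though for a shorter time.

The forecast, which sides with him, holds that “the solid is protected from further reaction”, but its figure for Tuesday's flask is lower: 65 % (55 % to 75 %), with more mono adduct. For Saturday's flask it gives 20 % (6 % to 40 %), with more tris adduct.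

Tuesday's flask ends with 69.3 % mono adduct and 12.8 % tris adduct. Saturday's flask ends with 27.8 % mono adduct, 62.3 % tris adduct, 21.9 % crystals and 62 % of its reagent, more than the first chemist's end.

    substrate + reagent → mono adduct (k = 3.00 /M/h)
    reagent + mono adduct → bis adduct (k = 2.80 /M/h)
    reagent + bis adduct → tris adduct (k = 3.30 /M/h)
    mono adduct ⇌ isomer of the product (K = 0.820, k = 0.140 /h)
    crystals ⇌ mono adduct, rate k5*(cs5 - [mono adduct]) while solid is left; crystals form when [mono adduct] > cs5 (solubility = 1.30 mM, k = 2.10 /h)

Saturday's flask has used 45.9 mM of reagent at 40.0 h, which is 76.5 % of the tris demand, and the rule gives 64.8 % tris adduct against the 62.3 % found. The same flask read at 4.0 d has 0 % substrate and 50 % of its reagent left, so 59.6 mM is used, 99.3 % of the demand, and the rule gives 99.0 %. That late flask is the first chemist's region: it holds 0 % crystals, 0.293 % mono adduct and 98.9 % tris adduct.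

(The data come from a simulation for an exercise.)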